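The runs were computed with made-up constants; the scatter is artificial.

I begin with a subtraction. The flask holds 50 µM of free catalyst against 28 µM of impurity, the smaller amount and so the limiting reagent of a one-to-one poisoning, and what remains I call live catalyst, the charge less the impurity, 22.0 µM.

in all of them: left-handed substrate 0.10 M; right-handed substrate 0.10 M; impurity 28 µM

| run | reagent | free catalyst | remark | time |
|---|---|---|---|---|
| Tuesday's | 0.10 M | 50 µM | run made earlier |  |
| Monday's | 0.15 M | 50 µM | run made earlier |  |
| Thursday's | 0.20 M | 100 µM | run made earlier |  |
| flask | 0.200 M | 50 µM |  | 1.5 h |

- Tuesday's (time / min: left-handed substrate / %, right-handed substrate / %): 10.0: 48.9, 48.9; 20.0: 47.1, 47.5; 25.0: 47.3, 46.5; 40.0: 46.1, 45.0; 50.0: 44.7, 43.9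
- Monday's (time / min: left-handed substrate / %, right-handed substrate / %): 10.0: 48.2, 48.1; 20.0: 46.0, 46.6; 25.0: 45.7, 45.5; 40.0: 43.6, 44.0; 50.0: 41.0, 43.1
- Thursday's (time / min: left-handed substrate / %, right-handed substrate / %): 5.00: 45.0, 45.4; 15.0: 40.2, 39.6; 25.0: 34.3, 34.9; 40.0: 30.2, 29.0; 50.0: 27.0, 27.0

(scatter of a reading: 0.5 percentage points)

- free catalyst is single-handed; left-handed substrate and right-handed substrate are mirror images of each other, charged as a racemate, each of them at the stated concentration
- what was read earlier has a scatter of 0.5 percentage points, one standard deviation
- an excess is the difference of the two amounts in percent of their sum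
- an excess is below zero if the other one leads

- part of the left-handed substrate and right-handed substrate charged together that has reacted at 1.5 h
- excess of left-handed product over right-handed product in the product at 1.5 h
- excess of right-handed substrate over left-handed substrate among what is left of the two at 1.5 h

The readings test this. From Tuesday's run to Thursday's, reagent and catalyst both double, so charged catalyst predicts an early loss rate higher by a factor 4.00, whereas live catalyst predicts 6.55; I read 7.74, nearer the second. I take the rate as first order in reagent, substrate and live catalyst. Thursday's run and the flask both charge reagent equal to the two substrates together, so the ratio of reacted to unreacted substrate grows in proportion to live catalyst and time. Thursday's last reading gives that ratio as 0.852, which scales for the flask to 0.469, so my own reckoning is 31.9 % reacted. The two substrates read alike, so I expect the substrate excess near zero; these readings hold no product, so they give me no ground for the product excess.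

The forecast says 32.3 %, 0 % and 0 %, “meaning the impurity kills catalyst 1:1”.

The flask gives 32.0 %, 2.88 % and 0.0537 %, all within the forecast's margins, by this scheme:

    reagent + free catalyst + left-handed substrate → free catalyst + left-handed product (k = 2060 M⁻² min⁻¹)
    reagent + free catalyst + right-handed substrate → free catalyst + right-handed product (k = 309 M⁻² min⁻¹)
    left-handed substrate ⇌ right-handed substrate (k = 2.44 min⁻¹)
    free catalyst + impurity → spent catalyst (k = 83900 M⁻¹ min⁻¹)
    left-handed product ⇌ right-handed product (k = 0.100 min⁻¹)

Free catalyst in the flask stands at 44.0 % of its charge at 0.150 h and 44.0 % at 1.50 h, with impurity at 0 %. The neighbouring flask, with 7.00 µM of impurity, has live catalyst 43.0 µM, so its ratio becomes 0.916 and I reckon 47.8 % reacted; that flask gives 47.8 %, with free catalyst at 86.0 % of its charge.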